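**Retrosynthetic overview**

1. The 1,2-dioxane (the only ring) is closed last: the C6–O bond forms by a 6-exo photoredox radical hydroperoxy-cyclisation of the open-chain (3R)-hydroperoxy (6Z)-diene acid 19. This step also sets C6 and creates the (E)-C7=C8 alkene with its methyl group.
2. C3–OOH comes from catalyst-controlled conjugate peroxidation of enal 16, followed by CHO → CO2H.
3. The (6Z)-diene comes from a three-component coupling: syn-carbocupration of but-1-yne by a C1–C5 Grignard reagent, then Pd coupling with the C8–C14 vinyl triflate 6.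
4. C4 comes from Cu-catalysed asymmetric SN2′ ethylation of (E)-1,4-dibromobut-2-ene; C1–C2 are added by cross-metathesis with acrolein acetal.
5. C10 comes from Rh-catalysed asymmetric 1,4-addition of an (E)-butenylboron reagent (from but-1-yne) to (E)-hex-3-en-2-one.

Assumption: locants C1–C14 follow the open-chain acid (C1 = CO2H; C3 and C6 = the peroxide carbons; C8′ = the carbon on C8 that ends as the methyl group); Ph2C(OMe)OOH (from ozonolysis of 1,1-diphenylethene in MeOH) is treated as a reagent, and the catalyst/ligand enantiomers named are those expected from the usual stereochemical models to give the stated configurations.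

**Step 1**
Reactants: 1 but-1-yne; 2 (E)-hex-3-en-2-one
Product: 4 (R,E)-4-ethyloct-5-en-2-one, via alkenylcatecholborane 3 (not isolated)
Conditions: catecholborane, sealed tube, 70 °C; then 2, Rh(acac)(C2H4)2 (3 mol %), (S)-BINAP (3.3 mol %), Et3N, dioxane/H2O 10:1, 100 °C
Reagents that add atoms: none
Why: syn-hydroboration gives the (E)-alkenylboronate, and Rh/(S)-BINAP-catalysed 1,4-addition (Hayashi–Miyaura) transfers the alkenyl group to one face of the E-enone, setting C10 as R under ligand control.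

**Step 2**
Reactants: 4 (R,E)-4-ethyloct-5-en-2-one
Product: 6 (R,E)-4-ethylocta-1,5-dien-2-yl trifluoromethanesulfonate, via lithium enolate 5 (not isolated)
Conditions: LDA (commercial, 1.1 equiv), THF, −78 °C; PhNTf2, −78 → 0 °C
Reagents that add atoms: N-phenylbis(trifluoromethanesulfonimide), O=S(=O)(N(c1ccccc1)S(=O)(=O)C(F)(F)F)C(F)(F)F
Why: kinetic deprotonation occurs at the methyl group rather than the β-branched CH2, and O-triflation of the enolate gives the 2-substituted vinyl triflate; C10 is not α to the carbonyl and is untouched.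

**Step 3**
Reactants: 7 (E)-1,4-dibromobut-2-ene
Product: 8 (S)-3-(bromomethyl)pent-1-ene
Conditions: EtMgBr (1.2 equiv), CuBr·SMe2 (1 mol %), (R,R)-Taniaphos (1.2 mol %; the ligand enantiomer that gives the S-bromide), CH2Cl2, −78 °C
Reagents that add atoms: ethylmagnesium bromide, CC[Mg]Br
Why: Cu-catalysed asymmetric allylic alkylation delivers ethyl in an anti-SN2′ sense to give the branched homoallylic bromide, and the chiral ferrocenyl diphosphine sets the future C4 stereocentre.

**Step 4**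
Reactants: 8 (S)-3-(bromomethyl)pent-1-ene; 9 3,3-dimethoxyprop-1-ene
Product: 10 (S,E)-5-bromo-4-ethyl-1,1-dimethoxypent-2-ene
Conditions: Hoveyda–Grubbs II (3 mol %), 9 (4 equiv), CH2Cl2, 40 °C
Reagents that add atoms: none
Why: olefin cross-metathesis between the allylic-branched terminal alkene and excess acrolein acetal is E-selective and does not touch the allylic stereocentre or the primary bromide.

**Step 5**
Reactants: 10 (S,E)-5-bromo-4-ethyl-1,1-dimethoxypent-2-ene; 1 but-1-yne; 6 (R,E)-4-ethylocta-1,5-dien-2-yl trifluoromethanesulfonate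
Product: 15 (2E,4R,6Z,10R,11E)-4,6,10-triethyl-1,1-dimethoxy-8-methylidenetetradeca-2,6,11-triene, via Grignard reagent 11 (not isolated), via alkylcopper 12 (not isolated), via alkenylcopper 13 (not isolated), via alkenylzinc bromide 14 (not isolated)
Conditions: Mg, Et2O, 23 °C; CuBr·SMe2 (1.0 equiv), −35 °C; 1 (1.2 equiv), −25 °C, 2 h; ZnBr2, THF; then 6, Pd(PPh3)4 (5 mol %), −20 → 23 °C
Reagents that add atoms: none
Why: Normant carbocupration adds the alkylcopper syn and regioselectively across but-1-yne so the C5 chain and the metal are cis, and transmetalation to zinc followed by Negishi coupling with the vinyl triflate proceeds with retention, giving the diene with C5 cis to C8 (6Z).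

**Step 6**
Reactants: 15 (2E,4R,6Z,10R,11E)-4,6,10-triethyl-1,1-dimethoxy-8-methylidenetetradeca-2,6,11-triene
Product: 16 (2E,4R,6Z,10R,11E)-4,6,10-triethyl-8-methylidenetetradeca-2,6,11-trienal
Conditions: PPTS (10 mol %), acetone/H2O 10:1, 23 °C
Reagents that add atoms: water, O
Why: mild acid hydrolysis of the allylic dimethyl acetal releases the E-enal without protonating the diene or epimerising C4.

**Step 7**
Reactants: 16 (2E,4R,6Z,10R,11E)-4,6,10-triethyl-8-methylidenetetradeca-2,6,11-trienal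
Product: 17 (3R,4R,6Z,10R,11E)-4,6,10-triethyl-3-[(methoxydiphenylmethyl)peroxy]-8-methylidenetetradeca-6,11-dienal
Conditions: (R)-α,α-bis[3,5-bis(trifluoromethyl)phenyl]prolinol TMS ether (10 mol %), Ph2C(OMe)OOH (1.5 equiv), PhCO2H (10 mol %), toluene, 0 °C
Reagents that add atoms: α-methoxydiphenylmethyl hydroperoxide, COC(OO)(c1ccccc1)c1ccccc1
Why: organocatalytic asymmetric peroxidation (iminium-activated oxa-Michael addition): the diarylsilyloxymethyl group of the (R)-catalyst shields the Re face of C3 in the E-iminium, so the hydroperoxide adds to the Si face and sets C3 as R (syn to the C4 ethyl) under catalyst control.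

**Step 8**
Reactants: 17 (3R,4R,6Z,10R,11E)-4,6,10-triethyl-3-[(methoxydiphenylmethyl)peroxy]-8-methylidenetetradeca-6,11-dienal
Product: 19 (3R,4R,6Z,10R,11E)-4,6,10-triethyl-3-hydroperoxy-8-methylidenetetradeca-6,11-dienoic acid, via peroxyketal acid 18 (not isolated)
Conditions: NaClO2, NaH2PO4, 2-methyl-2-butene (excess), t-BuOH/H2O, 0 °C; then AcOH/THF/H2O 3:1:1, 23 °C
Reagents that add atoms: sodium chlorite, [Na+].[O-]Cl=O
Why: Pinnick oxidation converts the aldehyde to the acid under weakly acidic conditions that spare the peroxide and (with the HOCl scavenger) the alkenes, and the very acid-labile monoperoxyketal is then hydrolysed to the free hydroperoxide without breaking the C3–O bond.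

**Step 9**
Reactants: 19 (3R,4R,6Z,10R,11E)-4,6,10-triethyl-3-hydroperoxy-8-methylidenetetradeca-6,11-dienoic acid
Product: 20 2-[(3R,4R,6R)-4,6-diethyl-6-[(1E,4R,5E)-4-ethyl-2-methylocta-1,5-dien-1-yl]-1,2-dioxan-3-yl]acetic acid
Conditions: 9-mesityl-3,6-di-tert-butyl-10-phenylacridinium BF4 (5 mol %), 2-phenylmalononitrile (0.5 equiv), degassed DCE (0.02 M), 450 nm LEDs, 23 °C
Reagents that add atoms: none
Why: Proposed new method: the excited acridinium oxidises the electron-rich diene to its radical cation (or the OOH to a peroxyl radical by proton-coupled electron transfer; both converge), the peroxide oxygen adds 6-exo to C6 (the only site that gives an allyl radical in a six-membered ring), the β-peroxy allyl radical takes H from 2-phenylmalononitrile at the unhindered CH2 terminus to form the C7=C8 alkene and the C8 methyl, and the reduced acridine reduces the malononitrile radical to close a redox-neutral cycle (closest known reactions: acridinium-photoredox polar-radical-crossover hydroetherification of alkenols and 6-exo peroxyl-radical cyclisations); in the chair transition state the C4 ethyl is equatorial and the C3 side chain axial, and A1,3 strain in the 6Z alkene (C8 cis to C5) forces the dienyl arm pseudo-equatorial and the C6 ethyl pseudo-axial, giving 6R, while the gauche s-cis conformation of the 2,4,4-trisubstituted diene places C6 cis to the new methyl, giving the E alkene.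

**Compound list**

1 | but-1-yne | CCC#C | starting material
2 | (E)-hex-3-en-2-one | CC/C=C/C(C)=O | starting material
3 | 2-[(E)-but-1-en-1-yl]-1,3,2-benzodioxaborole | CC/C=C/B1Oc2ccccc2O1 | intermediate
4 | (R,E)-4-ethyloct-5-en-2-one | CC/C=C/[C@H](CC)CC(C)=O | intermediate
5 | lithium (R,E)-4-ethylocta-1,5-dien-2-olate | CC/C=C/[C@H](CC)CC(=C)O[Li] | intermediate
6 | (R,E)-4-ethylocta-1,5-dien-2-yl trifluoromethanesulfonate | CC/C=C/[C@H](CC)CC(=C)OS(=O)(=O)C(F)(F)F | intermediate
7 | (E)-1,4-dibromobut-2-ene | BrC/C=C/CBr | starting material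
8 | (S)-3-(bromomethyl)pent-1-ene | BrC[C@@H](CC)C=C | intermediate
9 | 3,3-dimethoxyprop-1-ene (acrolein dimethyl acetal) | C=CC(OC)OC | starting material
10 | (S,E)-5-bromo-4-ethyl-1,1-dimethoxypent-2-ene | BrC[C@@H](CC)/C=C/C(OC)OC | intermediate
11 | [(S,E)-2-ethyl-5,5-dimethoxypent-3-en-1-yl]magnesium bromide | Br[Mg]C[C@@H](CC)/C=C/C(OC)OC | intermediate
12 | [(S,E)-2-ethyl-5,5-dimethoxypent-3-en-1-yl]copper | [Cu]C[C@@H](CC)/C=C/C(OC)OC | intermediate
13 | [(1Z,4R,5E)-2,4-diethyl-7,7-dimethoxyhepta-1,5-dien-1-yl]copper | [Cu]/C=C(CC)\C[C@@H](CC)/C=C/C(OC)OC | intermediate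
14 | [(1Z,4R,5E)-2,4-diethyl-7,7-dimethoxyhepta-1,5-dien-1-yl]zinc bromide | Br[Zn]/C=C(CC)\C[C@@H](CC)/C=C/C(OC)OC | intermediate
15 | (2E,4R,6Z,10R,11E)-4,6,10-triethyl-1,1-dimethoxy-8-methylidenetetradeca-2,6,11-triene | CC/C=C/[C@H](CC)CC(=C)/C=C(CC)\C[C@@H](CC)/C=C/C(OC)OC | intermediate
16 | (2E,4R,6Z,10R,11E)-4,6,10-triethyl-8-methylidenetetradeca-2,6,11-trienal | CC/C=C/[C@H](CC)CC(=C)/C=C(CC)\C[C@@H](CC)/C=C/C=O | intermediate
17 | (3R,4R,6Z,10R,11E)-4,6,10-triethyl-3-[(methoxydiphenylmethyl)peroxy]-8-methylidenetetradeca-6,11-dienal | CC/C=C/[C@H](CC)CC(=C)/C=C(CC)\C[C@@H](CC)[C@@H](CC=O)OOC(OC)(c1ccccc1)c1ccccc1 | intermediate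
18 | (3R,4R,6Z,10R,11E)-4,6,10-triethyl-3-[(methoxydiphenylmethyl)peroxy]-8-methylidenetetradeca-6,11-dienoic acid | CC/C=C/[C@H](CC)CC(=C)/C=C(CC)\C[C@@H](CC)[C@@H](CC(=O)O)OOC(OC)(c1ccccc1)c1ccccc1 | intermediate
19 | (3R,4R,6Z,10R,11E)-4,6,10-triethyl-3-hydroperoxy-8-methylidenetetradeca-6,11-dienoic acid | CC/C=C/[C@H](CC)CC(=C)/C=C(CC)\C[C@@H](CC)[C@@H](CC(=O)O)OO | intermediate
20 | 2-[(3R,4R,6R)-4,6-diethyl-6-[(1E,4R,5E)-4-ethyl-2-methylocta-1,5-dien-1-yl]-1,2-dioxan-3-yl]acetic acid | CC/C=C/[C@H](CC)C/C(C)=C/[C@@]1(CC)C[C@@H](CC)[C@@H](CC(=O)O)OO1 | target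

**Step count and risks**

Total steps: 9. Longest linear sequence: 7 (steps 1, 2, 5, 6, 7, 8, 9; the branch through steps 3 and 4 is equally long).

Most likely to fail, first: step 9. Hydrogen transfer to the β-peroxy allyl radical may be too slow, so that epoxide formation by attack of the radical on the O–O bond, or hydrogen delivery at C7, competes. The C7=C8 geometry and the C6 configuration rest on conformational arguments only. The fallback sets out from 19 and forms the C6–O bond by electrophilic cycloperoxymercuration instead (Hg(OAc)2, CH2Cl2, 0 °C). The hydroperoxide attacks the mercury-activated diene at C6 in the same chair, giving the allylic organomercurial 2-[(3R,4R,6R)-6-[(4R,5E)-1-(acetyloxymercurio)-4-ethyl-2-methylideneoct-5-en-1-yl]-4,6-diethyl-1,2-dioxan-3-yl]acetic acid F1. Reductive demercuration (NaBH4, aqueous NaOH, 0 °C) then delivers hydrogen to the CH2 terminus and comes back to the route at 20.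

Second: step 7. The γ-branched enal may react slowly, epoxidation through the enamine may compete, and dienamine formation could erode C4. The fallback sets out from 16 and installs the C3 oxygen by reagent-controlled epoxidation followed by SN2 inversion:
- Luche reduction (NaBH4, CeCl3, MeOH) gives (2E,4R,6Z,10R,11E)-4,6,10-triethyl-8-methylidenetetradeca-2,6,11-trien-1-ol F2.
- Sharpless epoxidation (Ti(OiPr)4, D-(−)-diethyl tartrate, t-BuOOH, −20 °C) gives (2R,3R,4R,6Z,10R,11E)-2,3-epoxy-4,6,10-triethyl-8-methylidenetetradeca-6,11-dien-1-ol F3.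
- Red-Al opens the epoxide at C2 to (3S,4R,6Z,10R,11E)-4,6,10-triethyl-8-methylidenetetradeca-6,11-diene-1,3-diol F4.
- TBSCl/imidazole gives the primary silyl ether (3S,4R,6Z,10R,11E)-1-[(tert-butyldimethylsilyl)oxy]-4,6,10-triethyl-8-methylidenetetradeca-6,11-dien-3-ol F5.
- MsCl/Et3N gives (3S,4R,6Z,10R,11E)-1-[(tert-butyldimethylsilyl)oxy]-4,6,10-triethyl-8-methylidenetetradeca-6,11-dien-3-yl methanesulfonate F6.
- Displacement with 2-methoxyprop-2-yl hydroperoxide (CsOH, DMF) inverts C3 to tert-butyl{[(3R,4R,6Z,10R,11E)-4,6,10-triethyl-3-[(2-methoxypropan-2-yl)peroxy]-8-methylidenetetradeca-6,11-dien-1-yl]oxy}dimethylsilane F7.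
- TBAF gives (3R,4R,6Z,10R,11E)-4,6,10-triethyl-3-[(2-methoxypropan-2-yl)peroxy]-8-methylidenetetradeca-6,11-dien-1-ol F8.
- TEMPO/PhI(OAc)2 in MeCN/H2O gives (3R,4R,6Z,10R,11E)-4,6,10-triethyl-3-[(2-methoxypropan-2-yl)peroxy]-8-methylidenetetradeca-6,11-dienoic acid F9.
- Aqueous acetic acid removes the peroxyketal and comes back to the route at 19.

Third: step 5. The homoallylic Grignard reagent carries an allylic acetal and may cyclise or eliminate, and the carbocupration of but-1-yne by a β-branched alkylcopper may be inefficient. The fallback sets out from 10 and avoids the Grignard reagent. Finkelstein exchange (NaI, acetone) gives (S,E)-4-ethyl-5-iodo-1,1-dimethoxypent-2-ene F10. Copper-catalysed borylcupration of 1 with alkylative trapping by F10 (CuCl, Xantphos, B2pin2, KOtBu, THF) gives 2-[(1Z,4R,5E)-2,4-diethyl-7,7-dimethoxyhepta-1,5-dien-1-yl]-4,4,5,5-tetramethyl-1,3,2-dioxaborolane F11, with the alkyl chain and boron cis. Suzuki–Miyaura coupling with 6 (Pd(dppf)Cl2, K3PO4, THF/H2O) comes back to the route at 15.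

**Further compounds**

F1 | step 9 | 2-[(3R,4R,6R)-6-[(4R,5E)-1-(acetyloxymercurio)-4-ethyl-2-methylideneoct-5-en-1-yl]-4,6-diethyl-1,2-dioxan-3-yl]acetic acid (both epimers at the Hg-bearing carbon) | CC/C=C/[C@H](CC)CC(=C)C([Hg]OC(C)=O)[C@@]1(CC)C[C@@H](CC)[C@@H](CC(=O)O)OO1
F2 | step 7 | (2E,4R,6Z,10R,11E)-4,6,10-triethyl-8-methylidenetetradeca-2,6,11-trien-1-ol | CC/C=C/[C@H](CC)CC(=C)/C=C(CC)\C[C@@H](CC)/C=C/CO
F3 | step 7 | (2R,3R,4R,6Z,10R,11E)-2,3-epoxy-4,6,10-triethyl-8-methylidenetetradeca-6,11-dien-1-ol | CC/C=C/[C@H](CC)CC(=C)/C=C(CC)\C[C@@H](CC)[C@H]1O[C@@H]1CO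
F4 | step 7 | (3S,4R,6Z,10R,11E)-4,6,10-triethyl-8-methylidenetetradeca-6,11-diene-1,3-diol | CC/C=C/[C@H](CC)CC(=C)/C=C(CC)\C[C@@H](CC)[C@@H](O)CCO
F5 | step 7 | (3S,4R,6Z,10R,11E)-1-[(tert-butyldimethylsilyl)oxy]-4,6,10-triethyl-8-methylidenetetradeca-6,11-dien-3-ol | CC/C=C/[C@H](CC)CC(=C)/C=C(CC)\C[C@@H](CC)[C@@H](O)CCO[Si](C)(C)C(C)(C)C
F6 | step 7 | (3S,4R,6Z,10R,11E)-1-[(tert-butyldimethylsilyl)oxy]-4,6,10-triethyl-8-methylidenetetradeca-6,11-dien-3-yl methanesulfonate | CC/C=C/[C@H](CC)CC(=C)/C=C(CC)\C[C@@H](CC)[C@@H](OS(C)(=O)=O)CCO[Si](C)(C)C(C)(C)C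
F7 | step 7 | tert-butyl{[(3R,4R,6Z,10R,11E)-4,6,10-triethyl-3-[(2-methoxypropan-2-yl)peroxy]-8-methylidenetetradeca-6,11-dien-1-yl]oxy}dimethylsilane | CC/C=C/[C@H](CC)CC(=C)/C=C(CC)\C[C@@H](CC)[C@@H](CCO[Si](C)(C)C(C)(C)C)OOC(C)(C)OC
F8 | step 7 | (3R,4R,6Z,10R,11E)-4,6,10-triethyl-3-[(2-methoxypropan-2-yl)peroxy]-8-methylidenetetradeca-6,11-dien-1-ol | CC/C=C/[C@H](CC)CC(=C)/C=C(CC)\C[C@@H](CC)[C@@H](CCO)OOC(C)(C)OC
F9 | step 7 | (3R,4R,6Z,10R,11E)-4,6,10-triethyl-3-[(2-methoxypropan-2-yl)peroxy]-8-methylidenetetradeca-6,11-dienoic acid | CC/C=C/[C@H](CC)CC(=C)/C=C(CC)\C[C@@H](CC)[C@@H](CC(=O)O)OOC(C)(C)OC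
F10 | step 5 | (S,E)-4-ethyl-5-iodo-1,1-dimethoxypent-2-ene | IC[C@@H](CC)/C=C/C(OC)OC
F11 | step 5 | 2-[(1Z,4R,5E)-2,4-diethyl-7,7-dimethoxyhepta-1,5-dien-1-yl]-4,4,5,5-tetramethyl-1,3,2-dioxaborolane | CC1(C)OB(/C=C(CC)\C[C@@H](CC)/C=C/C(OC)OC)OC1(C)C
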